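The smaller charge, larch at 1.7 M of G, shows 31.8% E at 15.0 min, and the larger, elm at 2.5 M, shows 32.7%: a gap of 0.9 percentage points, less than three times the scatter of 0.5 points, so percentages are read as free of the charge.

| flask | G | remark | time |
|---|---|---|---|
| elm | 2.5 M | the very flask that is asked about, followed so far |  |
| larch | 1.7 M | run made earlier |  |
| flask | 2.5 M |  | 1.5 h |

- elm (time / min: E / %, J / %): 5.00: 12.0, 0; 10.0: 22.9, 0.9; 15.0: 32.7, 0.9; 20.0: 39.2, 2.1; 25.0: 44.7, 2.1
- larch (time / min: E / %, J / %): 6.00: 14.5, 0.4; 15.0: 31.8, 1.6; 30.0: 51.0, 1.6; 50.0: 66.4, 2.4; 60.0: 70.2, 2.2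

(standard deviation of a reading: 0.5 percentage points)

- ratio of E to J at 25 s
- ratio of E to J at 1.5 h

The pooled readings, E standing over J standing, give a value 27.1, which is taken here as the selectivity factor S, E formed per J formed. But larch E bends: read as a reversible approach to a plateau, the gap left after 30.0 min is a share 0.376, the plateau reads 81.8%, and 1.5 h is reckoned to span N = 2.93 relaxation times, with the approach reckoned 94.7% complete. My own reckoning takes J as keeping what it receives and folds these into φ, the share of all E formed that still stands as E, so that the early ratio is S and the late ratio is Sφ. With G as what E lacks, φ is 0.724; putting the resulting J back into G and going round once more gives 0.773, hence a ratio of 20.9. The last larch ratio, 31.9, is a reading at 60.0 min whose scatter is a quarter of its J.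

The forecast stands with S early and parts from this reckoning late: 27 at 25 s and 29 at 1.5 h, holding that “J looks like a parallel product with a constant branching ratio”.

The flask gives 25.0 and 22.3.

    G ⇌ E (K = 12.0, k = 4.50 × 10⁻⁴ s⁻¹)
    G ⇌ J (K = 2.80, k = 1.80 × 10⁻⁵ s⁻¹)
    G ⇌ X (K = 16.0, k = 4.10 × 10⁻⁵ s⁻¹)

In this flask, half of the turnover of G into E up to the asked time was done by 0.323 h, and at 0.150 h G stood at 76.2% with J at 0.849%. At 1.50 h G was down to 11.2%, with E at 77.4%, J at 3.46% and the unseen X at 8.00%. Late ratio over early ratio in this flask is 0.892, against the reckoned φ of 0.773. The neighbour with 1.5 M of G gives 25.0 and 22.3, and so the same 0.892.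

The readings were computed on assumed constants, noise included.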